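# Proposed total synthesis of mururin C through a Vilsmeier–Arnold diformylation

## The problem

Mururin C (16) is a fully aromatic, achiral 2-arylbenzofuran, so there is no stereocentre to set and none that could steer another; every difficulty is one of regiochemistry and functional-group tolerance. Ring A (C3a to C7a) carries O1 at C7a, a methoxy group at C7 and a 3-hydroxypropyl chain at C5. This is the substitution pattern of dihydroconiferyl alcohol, with its phenol oxygen as O1 and its only free ortho carbon as C3a. The furan ring has to be grown from that ortho carbon and closed onto the phenol oxygen, with a formyl group at C3 and ring B at C2. Ring B is a 3-methoxycatechol joined para to its central oxygen, so its halide must carry exactly one methyl ether and two removable phenol masks. The free catechol oxidises easily, above all in base or next to palladium at high temperature. The aldehyde does not tolerate hydride reagents or strong nucleophiles, the primary alcohol is converted into a formate or chloride by chloroiminium reagents, and the two aryl methyl ethers must outlast the final ether cleavage. The enabling feature is C3: it bears two one-carbon units at the aldehyde oxidation level, the formyl carbon and C2, because the O1–C2=C3 unit is the dehydrated hemiacetal of an aldehyde. C3 is therefore the central carbon of an arylmalondialdehyde, benzylic and ortho to the ring A oxygen, and it can receive both carbons while it is still the methylene group of an arylacetic acid.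

## Retrosynthesis

**Unmasking (16 to 15).** The three O–CH2Ph bonds of 16 are cut last, leading to tribenzyl ether 15. Benzyl is the one mask that is inert to a hot chloroiminium reagent, hot aqueous hydroxide and carbonate at 100 °C, and that can still be removed without hydride or hydrogen next to the aldehyde. The forward step must cleave two aryl and one alkyl benzyl ether in one Lewis-acid operation while sparing two methyl ethers.

**C2–C1' bond (15 to 10 and 14).** Cutting the bond between C2 and ring B gives benzofuran-3-carbaldehyde 10 and aryl bromide 14. Aldehyde 10 has a single heteroaryl C–H bond, acidified by O1 and by the C3 formyl group, so ring B can be attached by C–H arylation without a halogen or metal on the benzofuran. Bringing ring B in before furan closure would require C2 at the ketone oxidation level, which cannot arise from a formamide carbon and would abandon the malondialdehyde logic. The coupling must tolerate an aldehyde; the alcohol stays benzylated because arylpalladium species can oxidise free primary alcohols.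

**O1–C2 bond (10 to 8).** Opening the furan at O1–C2 and adding water gives free phenol 9, and re-masking its phenol gives arylmalondialdehyde 8. Because the two aldehyde groups of 9 are equivalent, ring closure has no regiochemical question; whichever carbonyl is attacked becomes C2 and the other remains as the formyl group. The forward step must free one aryl benzyl ether in the presence of one alkyl benzyl ether, which acidolysis with a cation scavenger should do.

**C3–C2 and C3–CHO bonds (8 to 5, key disconnection).** Both one-carbon units are removed from C3 and a carboxyl group is added there, giving arylacetic acid 5. In the forward sense a chloroiminium reagent formylates the benzylic carbon twice while the carboxyl group leaves as CO2. This is preferred to formylating a preformed benzofuran at C3, which would need a C2-substituted benzofuran first and a separate construction of C2. The precursor is two carbons simpler, has no aldehyde, and its two benzyl ethers are already in place. The reaction must take place at the benzylic carbon and not on the dialkoxyarene ring.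

**C3a–C3 bond (5 to 3).** Acid 5 comes from ethyl ester 4, and cutting the aryl–CH2 bond of 4 leads to aryl bromide 3 and an acetate zinc enolate. The shorter-looking alternative, ortho-hydroxyalkylation of free phenol 1 with a two-carbon aldehyde acid followed by benzylic deoxygenation, was set aside for two reasons:
- it gives a 2-hydroxyarylacetic acid that lactonises;
- benzylating its aliphatic hydroxyl needs a strong base, which would also C-benzylate the activated methylene group.

The halide-first order installs both benzyl ethers before any acidic C–H bond exists.

**C–Br bond and benzyl ethers (3 to 1).** Removing the benzyl groups from 3 gives bromophenol 2, and removing bromine gives dihydroconiferyl alcohol 1. The para position of the phenol in 1 is blocked by the side chain, so electrophilic bromination should enter the one free ortho position, which is the future C3a.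

**Ring B (14 to 11).** Bromide 14 is the dibenzyl ether of catechol 13. A bromide of the 2,6-dimethoxyphenol type would be cheaper but carries one methyl ether too many, and its selective mono-demethylation is not dependable. Catechol 13 is instead traced through aryl formate 12 to 5-bromo-2-hydroxy-3-methoxybenzaldehyde 11. In 11 the formyl group sits exactly where the second hydroxyl is needed, so a Dakin oxidation gives the right pattern with bromine para to the central oxygen.

## Roads not taken

**Alternative 1:** Stobbe benzannulation of ring A onto a furan. The cut runs through ring A at C7–C7a. A Stobbe condensation of a 3-formylfuran with a succinic diester would give half-ester A1, and heating A1 with Ac2O and NaOAc would acylate the furan alpha carbon and aromatise to ethyl 7-acetoxybenzofuran-5-carboxylate A2.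
- Merits: cheap reagents, no transition metal, and an unambiguous 5,7-pattern on ring A; in these respects it is at least as good as the chosen plan.
- Weak points: A2 has nothing at C2 or C3 and the wrong groups on ring A. The acetate must become a methyl ether, the C5 ester must be extended by two carbons and reduced (about four steps), and ring B and the formyl group still need two further C–C bond formations.
- Comparison: the chosen plan starts from an arene that already has the C5 chain, the C7 methoxy group and O1, and it installs the C3 formyl group together with C2. This gives a clearly shorter linear sequence.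

**Alternative 2:** Copper domino C-arylation and O-arylation. The cuts are C3–C3a and C7a–O1. CuI (monovalent copper) and K2CO3 would couple the alpha carbon of keto ester A4 at the C–I bond of ortho-bromoiodoarene A3 and then the enolate oxygen at the neighbouring C–Br bond, giving benzofuran-3-carboxylate A5.
- Merits: this is the most convergent of the routes considered. Ring B, C2, C3 and its carbon substituent arrive in one step, and no separate C–H arylation is needed; on this point it is better than the chosen plan.
- Weak points: O1 comes from the keto ester, so A3 needs a bromine where the natural precursor has its phenol oxygen. A3 cannot be made from dihydroconiferyl alcohol and needs its own multistep arene synthesis. The O-arylation must occur at a bromide flanked by a methoxy group and the new C3a substituent. The ester of A5 must be reduced and re-oxidised to the aldehyde, and a silyl ether must be handled as well as the benzyl ethers.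
- Comparison: the chosen plan uses the natural oxygenation directly (the phenol oxygen of 1 becomes O1), delivers C3 at the aldehyde oxidation level without redox corrections, and uses one protecting-group type throughout.

**Alternative 3:** Dötz benzannulation of a furylcarbene. Ring A is cut at C6–C7, C4–C5 and C3a–C4. Carbene complex A6 of zerovalent chromium, with ring B already on the furan, would combine with terminal alkyne A7 and one CO ligand to give benzofuran-4-ol A8.
- Merits: convergent, the alkyne substituent is placed reliably at C5 and the methoxy group at C7, and ring B is present from the start; in convergence it matches or exceeds the chosen plan.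
- Weak points: A8 has a hydroxyl group at C4 that the target lacks, so it must be removed by triflation and reduction. The C3 formyl group is still missing and must be added afterwards. The method needs a stoichiometric chromium carbonyl reagent and an organolithium route to A6.
- Comparison: the chosen plan creates no superfluous functional group, needs no stoichiometric heavy metal, and forms the formyl group in the same step as C2.

Key step: step 5

Remark on the chemistry: mururin C has no stereocentre, so no step requires stereocontrol; BrZnCH2CO2Et is taken as the purchasable THF solution and is not prepared in the flask.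

## Route

Step 1
Reactants: 1 dihydroconiferyl alcohol [4-(3-hydroxypropyl)-2-methoxyphenol]
Product: 2 2-bromo-4-(3-hydroxypropyl)-6-methoxyphenol
Conditions: NBS (1.0 equiv), MeCN, 0 °C
Reagents that add atoms: N-bromosuccinimide, O=C1CCC(=O)N1Br
Why: Electrophilic aromatic bromination; the free phenol is the strongest director and its para position is blocked by the side chain, so bromine should enter the only free ortho position (the future C3a), as in the halogenation of other 4-substituted guaiacols.

Step 2
Reactants: 2 2-bromo-4-(3-hydroxypropyl)-6-methoxyphenol
Product: 3 2-(benzyloxy)-1-bromo-5-[3-(benzyloxy)propyl]-3-methoxybenzene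
Conditions: NaH (2.5 equiv), BnBr (2.4 equiv), n-Bu4NI (cat.), DMF, 0 °C to rt
Reagents that add atoms: benzyl bromide, BrCc1ccccc1
Why: Double Williamson etherification of the phenoxide and the primary alkoxide; at this stage the molecule has no acidic C–H bond, so a strong base can be used without C-alkylation, and the aryl bromide is inert.

Step 3
Reactants: 3 2-(benzyloxy)-1-bromo-5-[3-(benzyloxy)propyl]-3-methoxybenzene
Product: 4 ethyl 2-{2-(benzyloxy)-5-[3-(benzyloxy)propyl]-3-methoxyphenyl}acetate
Conditions: BrZnCH2CO2Et (1.5 equiv, THF solution), Pd2(dba)3 (2.5 mol %), XPhos (10 mol %), THF, 65 °C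
Reagents that add atoms: (2-ethoxy-2-oxoethyl)zinc bromide, CCOC(=O)C[Zn]Br
Why: Negishi-type alpha-arylation of a Reformatsky zinc enolate: zerovalent palladium inserts into the C–Br bond, the zinc enolate transmetalates and reductive elimination forms the aryl–CH2 bond (C3a–C3); the neutral zinc reagent needs no strong base, so the ester does not self-condense and the benzyl ethers are untouched.

Step 4
Reactants: 4 ethyl 2-{2-(benzyloxy)-5-[3-(benzyloxy)propyl]-3-methoxyphenyl}acetate
Product: 5 2-{2-(benzyloxy)-5-[3-(benzyloxy)propyl]-3-methoxyphenyl}acetic acid
Conditions: LiOH·H2O (3 equiv), THF/MeOH/H2O, rt; then 1 M HCl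
Reagents that add atoms: lithium hydroxide, [Li+].[OH-]
Why: Saponification of an unhindered ethyl ester by acyl substitution; both benzyl ethers are inert to hydroxide and nothing else in the molecule is hydrolysable.

Step 5
Reactants: 5 2-{2-(benzyloxy)-5-[3-(benzyloxy)propyl]-3-methoxyphenyl}acetic acid
Product: 8 2-{2-(benzyloxy)-5-[3-(benzyloxy)propyl]-3-methoxyphenyl}propanedial (arylmalondialdehyde, largely enolised), via vinamidinium chloride 6 (not isolated), via aminoacrolein 7 (not isolated)
Conditions: POCl3 (3 equiv), DMF, 0 to 80 °C; then aq. NaOH, 80 °C; then cold 1 M HCl to pH 3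
Reagents that add atoms: N,N-dimethylformamide, CN(C)C=O; water, O
Why: POCl3 and DMF form the chloroiminium (Vilsmeier) reagent, which activates the carboxyl group of 5; the enol or ketene form of the activated acid is attacked at the benzylic carbon by a first chloroiminium ion. The resulting iminium carboxylate loses CO2 to an enamine, which is formylated a second time to give vinamidinium salt 6, so that C3–C2 and C3–CHO are both made from DMF carbons. Aqueous NaOH hydrolyses 6 by way of aminoacrolein 7 to the sodium enolate of 8, and acidification releases the dialdehyde. The closest known reaction type is the Vilsmeier–Arnold conversion of arylacetic acids into 2-arylvinamidinium salts and 2-arylmalondialdehydes. No ring closes and no stereocentre is formed in this step. The selectivity needed is benzylic carbon over ring carbon: the ketene and enamine carbons are far more nucleophilic than a dialkoxybenzene whose two free positions each lie between two substituents, and the cationic vinamidinium unit deactivates the ring further once formed. The benzyl ether on the ortho oxygen keeps the phenol from lactonising with the activated acid, and both benzyl ethers tolerate the chloroiminium reagent and the hot alkali, which a free or silylated alcohol would not.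

Step 6
Reactants: 8 2-{2-(benzyloxy)-5-[3-(benzyloxy)propyl]-3-methoxyphenyl}propanedial
Product: 10 5-[3-(benzyloxy)propyl]-7-methoxy-1-benzofuran-3-carbaldehyde, via free phenol dialdehyde 9 (not isolated)
Conditions: pentamethylbenzene (3 equiv), TFA, rt
Reagents that add atoms: none
Why: Acidolysis of the aryl benzyl ether, with the benzyl cation captured by pentamethylbenzene (Friedel–Crafts), is a known way to free phenols while primary alkyl benzyl ethers stay intact, and here the neighbouring protonated enal can assist departure of the benzyl group; the phenol of 9 then adds 5-exo-trig to one of the two equivalent aldehyde carbons and acid-catalysed loss of water aromatises the furan, leaving the other aldehyde as the C3 formyl group.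

Step 7
Reactants: 11 5-bromo-2-hydroxy-3-methoxybenzaldehyde
Product: 13 5-bromo-3-methoxybenzene-1,2-diol, via aryl formate 12 (not isolated)
Conditions: 30% H2O2, aq. NaOH, 0 °C to rt, N2; then HCl
Reagents that add atoms: hydrogen peroxide, OO
Why: Dakin oxidation: hydroperoxide adds to the aldehyde, the electron-rich aryl group migrates to oxygen to give formate 12, and the alkali hydrolyses it at once to the catechol; this is the standard conversion of ortho-vanillin-type aldehydes into 3-methoxycatechols and places bromine para to the central oxygen.

Step 8
Reactants: 13 5-bromo-3-methoxybenzene-1,2-diol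
Product: 14 1,2-bis(benzyloxy)-5-bromo-3-methoxybenzene
Conditions: BnBr (2.3 equiv), K2CO3 (3 equiv), DMF, 60 °C, N2
Reagents that add atoms: benzyl bromide, BrCc1ccccc1
Why: Double Williamson O-benzylation of the catechol with a mild base under nitrogen, since the catecholate is air-sensitive; the aryl bromide does not react.

Step 9
Reactants: 10 5-[3-(benzyloxy)propyl]-7-methoxy-1-benzofuran-3-carbaldehyde; 14 1,2-bis(benzyloxy)-5-bromo-3-methoxybenzene
Product: 15 2-[3,4-bis(benzyloxy)-5-methoxyphenyl]-5-[3-(benzyloxy)propyl]-7-methoxy-1-benzofuran-3-carbaldehyde
Conditions: Pd(OAc)2 (5 mol %), PCy3·HBF4 (10 mol %), PivOH (30 mol %), K2CO3 (2 equiv), DMA, 100 °C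
Reagents that add atoms: none
Why: Palladium-catalysed direct C–H arylation: zerovalent palladium inserts into the C–Br bond of 14 and the pivalate-bound divalent arylpalladium cleaves the C2–H bond of 10 by concerted metalation–deprotonation, this being the only heteroaryl C–H bond and the most acidic one because of O1 and the C3 formyl group; direct C2 arylation of benzofurans and of 3-formyl furans and thiophenes with aryl bromides is established, and the benzyl ethers keep both oxygenated rings inert.

Step 10
Reactants: 15 2-[3,4-bis(benzyloxy)-5-methoxyphenyl]-5-[3-(benzyloxy)propyl]-7-methoxy-1-benzofuran-3-carbaldehyde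
Product: 16 mururin C [2-(3,4-dihydroxy-5-methoxyphenyl)-5-(3-hydroxypropyl)-7-methoxy-1-benzofuran-3-carbaldehyde]
Conditions: BCl3 (6 equiv), pentamethylbenzene (9 equiv), CH2Cl2, −78 to −20 °C; then MeOH, aqueous work-up under N2
Reagents that add atoms: none
Why: Lewis-acid cleavage of benzyl ethers: BCl3 coordinates each ether oxygen and pentamethylbenzene traps the benzyl cation irreversibly (Friedel–Crafts), which prevents C-benzylation of the electron-rich rings; the two aryl methyl ethers have no chelating carbonyl neighbour and should survive at low temperature, and the aldehyde is not affected by a non-reducing Lewis acid.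

## Compound list

1 | dihydroconiferyl alcohol, 4-(3-hydroxypropyl)-2-methoxyphenol | COc1cc(CCCO)ccc1O | starting material
2 | 2-bromo-4-(3-hydroxypropyl)-6-methoxyphenol | COc1cc(CCCO)cc(Br)c1O | intermediate
3 | 2-(benzyloxy)-1-bromo-5-[3-(benzyloxy)propyl]-3-methoxybenzene | COc1cc(CCCOCc2ccccc2)cc(Br)c1OCc1ccccc1 | intermediate
4 | ethyl 2-{2-(benzyloxy)-5-[3-(benzyloxy)propyl]-3-methoxyphenyl}acetate | CCOC(=O)Cc1cc(CCCOCc2ccccc2)cc(OC)c1OCc1ccccc1 | intermediate
5 | 2-{2-(benzyloxy)-5-[3-(benzyloxy)propyl]-3-methoxyphenyl}acetic acid | OC(=O)Cc1cc(CCCOCc2ccccc2)cc(OC)c1OCc1ccccc1 | intermediate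
6 | N-[2-{2-(benzyloxy)-5-[3-(benzyloxy)propyl]-3-methoxyphenyl}-3-(dimethylamino)prop-2-en-1-ylidene]-N-methylmethanaminium chloride (vinamidinium chloride, formed in the flask) | CN(C)C=C(C=[N+](C)C)c1cc(CCCOCc2ccccc2)cc(OC)c1OCc1ccccc1.[Cl-] | intermediate
7 | 2-{2-(benzyloxy)-5-[3-(benzyloxy)propyl]-3-methoxyphenyl}-3-(dimethylamino)prop-2-enal (aminoacrolein, formed in the flask) | CN(C)C=C(C=O)c1cc(CCCOCc2ccccc2)cc(OC)c1OCc1ccccc1 | intermediate
8 | 2-{2-(benzyloxy)-5-[3-(benzyloxy)propyl]-3-methoxyphenyl}propanedial | O=CC(C=O)c1cc(CCCOCc2ccccc2)cc(OC)c1OCc1ccccc1 | intermediate
9 | 2-{5-[3-(benzyloxy)propyl]-2-hydroxy-3-methoxyphenyl}propanedial (formed in the flask) | O=CC(C=O)c1cc(CCCOCc2ccccc2)cc(OC)c1O | intermediate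
10 | 5-[3-(benzyloxy)propyl]-7-methoxy-1-benzofuran-3-carbaldehyde | O=Cc1coc2c(OC)cc(CCCOCc3ccccc3)cc12 | intermediate
11 | 5-bromo-2-hydroxy-3-methoxybenzaldehyde | COc1cc(Br)cc(C=O)c1O | starting material
12 | 5-bromo-2-hydroxy-3-methoxyphenyl formate (formed in the flask) | COc1cc(Br)cc(OC=O)c1O | intermediate
13 | 5-bromo-3-methoxybenzene-1,2-diol | COc1cc(Br)cc(O)c1O | intermediate
14 | 1,2-bis(benzyloxy)-5-bromo-3-methoxybenzene | COc1cc(Br)cc(OCc2ccccc2)c1OCc1ccccc1 | intermediate
15 | 2-[3,4-bis(benzyloxy)-5-methoxyphenyl]-5-[3-(benzyloxy)propyl]-7-methoxy-1-benzofuran-3-carbaldehyde | COc1cc(-c2oc3c(OC)cc(CCCOCc4ccccc4)cc3c2C=O)cc(OCc2ccccc2)c1OCc1ccccc1 | intermediate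
16 | mururin C, 2-(3,4-dihydroxy-5-methoxyphenyl)-5-(3-hydroxypropyl)-7-methoxy-1-benzofuran-3-carbaldehyde | COc1cc(-c2oc3c(OC)cc(CCCO)cc3c2C=O)cc(O)c1O | target

## Step count and least certain steps

Total step count: 10. Longest linear sequence: 8 steps (steps 1 to 6, then 9 and 10, from dihydroconiferyl alcohol 1); steps 7 and 8 prepare the ring B bromide.

**Step 5 (key step).** The most likely failure is diversion of the activated acid before decarboxylation. The neighbouring benzyloxy oxygen can attack the activated carboxyl group with loss of the benzyl group (debenzylative lactonisation). The sequence could also stall after the first formylation, or some ring formylation could occur at 80 °C. The fallback avoids any activated carboxyl group. It sets out from ester 4, which is reduced with i-Bu2AlH at −78 °C to 2-{2-(benzyloxy)-5-[3-(benzyloxy)propyl]-3-methoxyphenyl}acetaldehyde F1. This is converted with trimethyl orthoformate and catalytic TsOH in MeOH into dimethyl acetal F2. A single Vilsmeier–Arnold formylation of the acetal through its enol ether (POCl3, DMF, 60 °C), followed by alkaline hydrolysis and acidification, returns to the route at 8. In this variant C2 is the former ester carbon and only the formyl carbon comes from DMF.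

**Step 9.** The C2–H bond of an electron-poor benzofuran-3-carbaldehyde may react slowly with the electron-rich, hindered aryl bromide. Reduction or homocoupling of 14 and palladium-induced decarbonylation of the aldehyde could then win at the temperature needed. The fallback sets out from 10, which is converted with trimethyl orthoformate and PPTS in MeOH into 5-[3-(benzyloxy)propyl]-3-(dimethoxymethyl)-7-methoxy-1-benzofuran F3. Lithiation at C2 with n-BuLi in THF at −78 °C, transmetalation with ZnCl2 and Negishi coupling with bromide 14 under Pd(PPh3)4 give coupled acetal F4. Dilute aqueous HCl in THF returns to the route at 15.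

**Step 6.** The acidolysis may not be fully selective. Partial loss of the alkyl benzyl ether, C-benzylation of ring A by the released benzyl cation, or acid-induced self-condensation of the enolised dialdehyde before ring closure would all lower the return. The fallback gives up the selectivity. It sets out from 8, and BCl3 with pentamethylbenzene in CH2Cl2 (−78 to 0 °C) removes both benzyl groups, the cyclodehydration following on work-up to give 5-(3-hydroxypropyl)-7-methoxy-1-benzofuran-3-carbaldehyde F5. Re-benzylation of the primary alcohol under acidic conditions with benzyl 2,2,2-trichloroacetimidate and catalytic TfOH returns to the route at 10.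

**Step 10.** Cleavage of the primary alkyl benzyl ether may be slow at a temperature that still spares the methyl ethers. Warming risks demethylation next to the boron-bound oxygens, and the freed catechol can oxidise during work-up. The fallback replaces Lewis-acid cleavage by hydrogenolysis with the aldehyde masked. It sets out from 15, which is converted with ethylene glycol and catalytic TsOH in toluene with water removal into 2-{2-[3,4-bis(benzyloxy)-5-methoxyphenyl]-5-[3-(benzyloxy)propyl]-7-methoxy-1-benzofuran-3-yl}-1,3-dioxolane F6. Hydrogenolysis of the three benzyl ethers (H2, 1 atm, Pd(OH)2/C, EtOAc/MeOH) gives 5-[3-(1,3-dioxolan-2-yl)-5-(3-hydroxypropyl)-7-methoxy-1-benzofuran-2-yl]-3-methoxybenzene-1,2-diol F7. Acetal hydrolysis with dilute aqueous HCl in THF under nitrogen returns to the route at 16.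

## Further compounds

F1 | step 5 | 2-{2-(benzyloxy)-5-[3-(benzyloxy)propyl]-3-methoxyphenyl}acetaldehyde | O=CCc1cc(CCCOCc2ccccc2)cc(OC)c1OCc1ccccc1
F2 | step 5 | 2-(benzyloxy)-5-[3-(benzyloxy)propyl]-1-(2,2-dimethoxyethyl)-3-methoxybenzene | COC(OC)Cc1cc(CCCOCc2ccccc2)cc(OC)c1OCc1ccccc1
F3 | step 9 | 5-[3-(benzyloxy)propyl]-3-(dimethoxymethyl)-7-methoxy-1-benzofuran | COC(OC)c1coc2c(OC)cc(CCCOCc3ccccc3)cc12
F4 | step 9 | 2-[3,4-bis(benzyloxy)-5-methoxyphenyl]-5-[3-(benzyloxy)propyl]-3-(dimethoxymethyl)-7-methoxy-1-benzofuran | COC(OC)c1c(-c2cc(OC)c(OCc3ccccc3)c(OCc3ccccc3)c2)oc2c(OC)cc(CCCOCc3ccccc3)cc12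
F5 | step 6 | 5-(3-hydroxypropyl)-7-methoxy-1-benzofuran-3-carbaldehyde | O=Cc1coc2c(OC)cc(CCCO)cc12
F6 | step 10 | 2-{2-[3,4-bis(benzyloxy)-5-methoxyphenyl]-5-[3-(benzyloxy)propyl]-7-methoxy-1-benzofuran-3-yl}-1,3-dioxolane | COc1cc(-c2oc3c(OC)cc(CCCOCc4ccccc4)cc3c2C2OCCO2)cc(OCc2ccccc2)c1OCc1ccccc1
F7 | step 10 | 5-[3-(1,3-dioxolan-2-yl)-5-(3-hydroxypropyl)-7-methoxy-1-benzofuran-2-yl]-3-methoxybenzene-1,2-diol | COc1cc(-c2oc3c(OC)cc(CCCO)cc3c2C2OCCO2)cc(O)c1O
A1 | alternative 1 | (E)-3-(ethoxycarbonyl)-4-(furan-3-yl)but-3-enoic acid | CCOC(=O)/C(CC(=O)O)=C/c1ccoc1
A2 | alternative 1 | ethyl 7-acetoxybenzofuran-5-carboxylate | CCOC(=O)c1cc(OC(C)=O)c2occc2c1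
A3 | alternative 2 | tert-butyl[3-(4-bromo-3-iodo-5-methoxyphenyl)propoxy]dimethylsilane | COc1cc(CCCO[Si](C)(C)C(C)(C)C)cc(I)c1Br
A4 | alternative 2 | ethyl 3-[3,4-bis(benzyloxy)-5-methoxyphenyl]-3-oxopropanoate | CCOC(=O)CC(=O)c1cc(OC)c(OCc2ccccc2)c(OCc2ccccc2)c1
A5 | alternative 2 | ethyl 2-[3,4-bis(benzyloxy)-5-methoxyphenyl]-7-methoxy-5-[3-(tert-butyldimethylsilyloxy)propyl]benzofuran-3-carboxylate | CCOC(=O)c1c(-c2cc(OC)c(OCc3ccccc3)c(OCc3ccccc3)c2)oc2c(OC)cc(CCCO[Si](C)(C)C(C)(C)C)cc12
A6 | alternative 3 | pentacarbonyl{[5-(3,4-bis(benzyloxy)-5-methoxyphenyl)furan-2-yl](methoxy)methylidene}chromium | COC(c1ccc(-c2cc(OC)c(OCc3ccccc3)c(OCc3ccccc3)c2)o1)=[Cr](=C=O)(=C=O)(=C=O)(=C=O)=C=O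
A7 | alternative 3 | 5-(benzyloxy)pent-1-yne | C#CCCCOCc1ccccc1
A8 | alternative 3 | 2-[3,4-bis(benzyloxy)-5-methoxyphenyl]-5-(3-benzyloxypropyl)-7-methoxybenzofuran-4-ol | COc1cc(CCCOCc2ccccc2)c(O)c2cc(-c3cc(OC)c(OCc4ccccc4)c(OCc4ccccc4)c3)oc12
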